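Convert every percentage into product per litre, using each run's own charge, before drawing any line, since the two earlier runs differ in charge and the flask in question differs again.

all flasks: gas phase 42 mM (held)
- Sunday's: solid substrate 1.4 M; run made earlier
- Wednesday's: solid substrate 2.2 M; run made earlier
- flask: solid substrate 1.0 M; time 20 h

| run | time / h | product / % |
|---|---|---|
| Sunday's | 3.00 | 3.9 |
| Sunday's | 8.00 | 12.7 |
| Sunday's | 15.0 | 25.3 |
| Sunday's | 25.0 | 43.8 |
| Wednesday's | 2.00 | 1.3 |
| Wednesday's | 4.00 | 4.1 |
| Wednesday's | 10.0 | 10.6 |
| Wednesday's | 25.0 | 27.9 |

(scatter of a reading: 0.5 percentage points)

- solid, in amounts per volume of the solution: solid substrate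
- the numbers in the tables scatter by 0.5 percentage points (one standard deviation)
- at the start none of the solid substrate is in solution
- at the start none of the gas phase is in solution

* amount of product at 20 h, in percent of the solid substrate charged
* the change that raises the amount of product at 20 h, in percent of the solid substrate charged most ("none" if none brings more than 2 percentage points) (eta / zeta / beta / alpha / none)
* amount of product at 20 h, in percent of the solid substrate charged, after beta

- eta: doubling the transfer coefficient of the gas phase, all else as stated
- zeta: doubling the saturation concentration of gas phase, all else as stated
- beta: doubling the dissolution coefficient of the solid substrate, all else as stated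
- alpha: doubling the solubility of the solid substrate, all else as stated

At the last reading Sunday's run holds 0.613 M of product and Wednesday's run 0.614 M, so the concentrations agree although the percentages do not. Between its second and last readings Sunday's run gains 0.0256 M h⁻¹, and this gain of product concentration per hour is the plateau rate. Wednesday's run gains 0.0254 M h⁻¹ over its last two readings. Dividing one rate by the other removes the time and leaves 0.992, while the charges stand in a ratio of 1.57, which is an apparent zero order in the solid substrate across these two runs.

Followed in slow motion, the flask starts with nothing in solution, and Sunday's line, traced back, meets zero after a lag of 1.06 h. In the middle of the flask's run, my reckoning puts product climbing at the plateau rate. By the end this gives 48.5 % of the charge. By this reckoning the flask ends with 0.515 M of its charge not turned to product, less than the 0.787 M of Sunday's charge not turned to product at that run's last reading, so the line is carried past the stretch it was read on. The lag itself is worth 2.7 percentage points of this charge, which is the scale I expect for beta. Neither run varies the gas or the solubility.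

The forecast gives 48.5 % and names zeta, on the ground that "Raising gas saturation helps in both cases", and it puts beta at 49 %, a smaller gain than the scale I reckoned from the lag.

The flask gives 48.8 %, with zeta adding 28 points and beta reaching 51.3 %, and at 20.0 h the flask holds 0 % of solid substrate and 51.2 % as starting material.

    solid substrate ⇌ starting material, rate k1*(cs1 - [starting material]) while solid is left; crystals form when [starting material] > cs1 (solubility = 0.570 M, k = 0.0127 min⁻¹)
    gas phase ⇌ dissolved gas, rate k2*(csat - [dissolved gas]) (kL = 0.116 min⁻¹)
    2 dissolved gas → homo dimer (k = 0.149 L mol⁻¹ min⁻¹)
    starting material + dissolved gas → product (k = 0.0230 L mol⁻¹ min⁻¹)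

Carried to the neighbouring flask charged with 2.5 M and read at the same time, the plateau rate gives 19.4 % of that charge as product, and the product of that neighbouring flask stands at 19.5 %.

The data are calculated with made-up constants; the scatter is artificial.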